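**Retrosynthetic overview**
1. Isopanduratin A (ring A = trioxygenated benzene, ring B = cyclohexene, ring C = phenyl) is the dehydrative sum of three small achiral pieces: a ring A acetophenone, benzaldehyde (ring C) and (E)-β-ocimene.
2. Disconnections: C1–C2 and C5–C6 of ring B (retro-Diels–Alder; the retron is the C3=C4 alkene opposite the C1–C6 bond), then C1=C6 of the resulting chalcone (retro-aldol condensation). In the forward sense all three bonds are made in one flask on one chiral boron atom.
3. Enabling feature: on ring A the phenol O at C2' and the ketone O are 1,5-related (O–C2'–C1'–C=O) and clamp an (S)-VANOL borate into a six-membered 1,3,2-dioxaborine. This temporary ring acidifies the acetyl CH3, lowers the enone LUMO and holds the chiral diol over one enone face, while the C6' OMe forces the enone s-cis.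
4. Ring order: rings A and C are bought. A temporary sulfolene ring delivers geometrically pure (E)-β-ocimene (C2 prenylation, cheletropic loss of SO2). Ring B is closed last, and the C4' OH travels as a TIPS ether and is freed at the end.

Key step: step 4

Remark (locants): ring B is numbered C1 (acyl), C2 (prenyl), C3 (methyl), C4 (=CH), C5 (CH2), C6 (phenyl); primed locants belong to ring A.
Remark (supply): 1-(2,4-dihydroxy-6-methoxyphenyl)ethanone, (S)-VANOL (3,3'-diphenyl-[2,2'-binaphthalene]-1,1'-diol) and B(OPh)3 are taken as catalogue compounds.
Remark (stereo notation and facial sense): SMILES cannot carry the biaryl axis, so the (S) axis is given in the names only. The facial sense assigned to (S)-VANOL rests on a quadrant model of the spiroborate, and if practice showed the opposite sense, (R)-VANOL would take its place with nothing else changed.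

Step 1
Reactants: 1 3-methyl-2,5-dihydrothiophene 1,1-dioxide (3-methyl-3-sulfolene); 2 1-bromo-3-methylbut-2-ene (prenyl bromide)
Product: 3 (±)-3-methyl-2-(3-methylbut-2-en-1-yl)-2,5-dihydrothiophene 1,1-dioxide
Conditions: LiN(SiMe3)2 (1.05 equiv) added to 1 + 2 (1.2 equiv), THF/HMPA, −78 °C
Reagents that add atoms: none
Why: This is an α-sulfonyl carbanion alkylation of a 3-sulfolene in which adding the base to the premixed sulfolene and allylic bromide lets SN2 capture outrun ring opening of the anion, alkylation should favour C2 (between sulfur and the methyl-bearing alkene carbon) as is usual for 3-methyl-3-sulfolene with any C5 isomer removed by chromatography, and the new stereocentre is racemic and is erased in step 2.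

Step 2
Reactants: 3 (±)-3-methyl-2-(3-methylbut-2-en-1-yl)-2,5-dihydrothiophene 1,1-dioxide
Product: 4 (E)-β-ocimene, (3E)-3,7-dimethylocta-1,3,6-triene
Conditions: neat, BHT (cat.), 125 °C, 100 mbar, triene distilled into a cold receiver as it forms
Reagents that add atoms: none
Why: This is a cheletropic (retro-[4+1]) extrusion of SO2, suprafacial and disrotatory, in which the C2 substituent turns outward for steric reasons so that the trisubstituted diene alkene should form as the E isomer only, driven by gas loss and distillation.

Step 3
Reactants: 5 1-(2,4-dihydroxy-6-methoxyphenyl)ethanone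
Product: 6 1-[2-hydroxy-6-methoxy-4-(triisopropylsilyloxy)phenyl]ethanone
Conditions: iPr3SiCl (1.05 equiv), imidazole (1.5 equiv), CH2Cl2, 0 °C to rt
Reagents that add atoms: triisopropylsilyl chloride, CC(C)[Si](Cl)(C(C)C)C(C)C
Why: This is a chemoselective phenol silylation in which the C2' OH is hydrogen-bonded to the ketone and flanked by the acetyl group, so the bulky silyl chloride should take only the free and more acidic C4' OH, and no stereocentre is formed.

Step 4
Reactants: 6 1-[2-hydroxy-6-methoxy-4-(triisopropylsilyloxy)phenyl]ethanone; 7 benzaldehyde; 4 (E)-β-ocimene
Product: 11 4'-O-triisopropylsilyl-isopanduratin A, via acetophenone spiroborate 8 (not isolated), via chalcone spiroborate 9 (not isolated), via cycloadduct spiroborate 10 (not isolated)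
Conditions: (S)-VANOL (1.15 equiv), B(OPh)3 (1.1 equiv), PhCF3, 60 °C, then vacuum; 6, 7 (1.5 equiv), 4 (3 equiv), n-BuNH2 (20 mol %), 4 Å MS, PhCF3, 40 °C, all three components present from the start; then H2O, THF, rt
Reagents that add atoms: none
Why: Proposed new method: phenol 6 displaces phenoxide from the (S)-VANOL phenyl borate made in the flask to give spiroborate 8, whose boron-bound, oxocarbenium-like ketone makes the acetyl CH3 acidic enough for an amine-catalysed aldol condensation with 7 (deprotonation, addition, E1cB loss of water, which the sieves take up), and the (E)-chalcone chelate 9 so formed is the only low-LUMO alkene in the flask and is intercepted by diene 4 in a concerted, asynchronous [4+2] cycloaddition to 10, which mild hydrolysis opens to 11. The closest known reaction types are the amine-catalysed condensation of aromatic aldehydes with the methyl group of 1,3,2-dioxaborine chelates of 1,3-diketones and o-hydroxyaryl methyl ketones (boron-templated curcuminoid synthesis) and the chiral diol borate-promoted Diels–Alder reaction of preformed 2'-hydroxychalcones with 1,3-dienes, and what is new is that both run in one flask on the same chiral boron atom as a three-component domino condensation/cycloaddition. Ring B is closed by an intermolecular [4π+2π] cycloaddition, suprafacial on both partners, which forms C1–C2 and C5–C6 and leaves the C3=C4 alkene. The trans relation C1/C6 copies the E geometry of the chalcone, the cis relation C1/C2 follows from the E geometry of 4 (prenyl outside) combined with the endo position of the boron-bound acyl group, and the absolute sense (1R,2S,6R) is set by (S)-VANOL, whose vaulted naphthalene beneath the ketone half of the dioxaborine should leave only the Cα-Re/Cβ-Re face open to an endo approach. Regioselectivity (CH2 terminus of 4 to the benzylic β-carbon, prenyl-bearing terminus to Cα) is secured by the polarisation of the chelated enone, the low hindrance of the CH2 end and the 1-alkyl ("ortho") directing effect, which outweighs that of the 2-methyl group, and site selectivity in 4 is secured because only its first four carbons are conjugated, so the isolated Me2C=CH alkene is a spectator. A single reactive conformer is secured by the C6' methoxy group, which forces the chelated enone s-cis, and a racemic background is excluded because unbound chalcone does not react with 4 at this temperature, the diol is kept in slight excess over boron, and the C4' OTIPS group leaves the C2' OH as the only boron-binding phenol.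

Step 5
Reactants: 11 4'-O-triisopropylsilyl-isopanduratin A
Product: 12 isopanduratin A
Conditions: Bu4NF (1.1 equiv), AcOH (1.1 equiv), THF, 0 °C
Reagents that add atoms: none
Why: This is a fluoride-induced cleavage of an aryl silyl ether, fast because the departing phenoxide is para to the ketone, and the acetic acid buffer keeps the medium non-basic so that the C1 stereocentre next to the ketone and both alkenes stay untouched.

**Compound list**
1 | 3-methyl-2,5-dihydrothiophene 1,1-dioxide (3-methyl-3-sulfolene) | CC1=CCS(=O)(=O)C1 | starting material
2 | 1-bromo-3-methylbut-2-ene (prenyl bromide) | CC(C)=CCBr | starting material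
3 | (±)-3-methyl-2-(3-methylbut-2-en-1-yl)-2,5-dihydrothiophene 1,1-dioxide | CC1=CCS(=O)(=O)C1CC=C(C)C | intermediate
4 | (E)-β-ocimene, (3E)-3,7-dimethylocta-1,3,6-triene | C=C/C(C)=C/CC=C(C)C | intermediate
5 | 1-(2,4-dihydroxy-6-methoxyphenyl)ethanone | CC(=O)c1c(O)cc(O)cc1OC | starting material
6 | 1-[2-hydroxy-6-methoxy-4-(triisopropylsilyloxy)phenyl]ethanone | CC(=O)c1c(O)cc(O[Si](C(C)C)(C(C)C)C(C)C)cc1OC | intermediate
7 | benzaldehyde | O=Cc1ccccc1 | starting material
8 | acetophenone spiroborate: boron bound to both oxygens of (S)-VANOL and to the C2' phenolate O and ketone O of 6 | COc1cc(O[Si](C(C)C)(C(C)C)C(C)C)cc2O[B-]3(Oc4c5ccccc5cc(-c5ccccc5)c4-c4c(O3)c5ccccc5cc4-c4ccccc4)[O+]=C(C)c12 | intermediate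
9 | chalcone spiroborate: the same (S)-VANOL chelate carrying the (E)-styryl group on the ketone carbon | COc1cc(O[Si](C(C)C)(C(C)C)C(C)C)cc2O[B-]3(Oc4c5ccccc5cc(-c5ccccc5)c4-c4c(O3)c5ccccc5cc4-c4ccccc4)[O+]=C(/C=C/c4ccccc4)c12 | intermediate
10 | cycloadduct spiroborate: (S)-VANOL chelate of 11, ring B (1R,2S,6R) | COc1cc(O[Si](C(C)C)(C(C)C)C(C)C)cc2O[B-]3(Oc4c5ccccc5cc(-c5ccccc5)c4-c4c(O3)c5ccccc5cc4-c4ccccc4)[O+]=C(c12)[C@@H]1[C@H](CC=C(C)C)C(C)=CC[C@H]1c1ccccc1 | intermediate
11 | 4'-O-triisopropylsilyl-isopanduratin A, [2-hydroxy-6-methoxy-4-(triisopropylsilyloxy)phenyl][(1R,2S,6R)-3-methyl-2-(3-methylbut-2-en-1-yl)-6-phenylcyclohex-3-en-1-yl]methanone | COc1cc(O[Si](C(C)C)(C(C)C)C(C)C)cc(O)c1C(=O)[C@@H]1[C@H](CC=C(C)C)C(C)=CC[C@H]1c1ccccc1 | intermediate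
12 | isopanduratin A, (2,4-dihydroxy-6-methoxyphenyl)[(1R,2S,6R)-3-methyl-2-(3-methylbut-2-en-1-yl)-6-phenylcyclohex-3-en-1-yl]methanone | COc1cc(O)cc(O)c1C(=O)[C@@H]1[C@H](CC=C(C)C)C(C)=CC[C@H]1c1ccccc1 | target

**Total step count:** 5
**Longest linear sequence:** 4 (steps 1, 2, 4, 5)

**Steps most likely to fail**

1. Step 4 (the step with the proposed new method).
   - Risk: the condensation may stall on the electron-rich chelated acetophenone. The water and amine may also strip the diol from boron, so that the cascade stops before the cycloaddition or loses facial control.
   - Fallback (known chemistry, sets out from 5, comes back at 11): condensation and cycloaddition are separated. Compound 5 is condensed with 7 under Claisen–Schmidt conditions (KOH, EtOH/H2O, rt) to cardamonin F1. Its free C4' OH is silylated (iPr3SiCl, imidazole, CH2Cl2) to 4'-O-triisopropylsilylcardamonin F2. F2 is then bound to preformed (S)-VANOL phenyl borate (giving 9) and treated with 4 (PhCF3, 4 Å MS, no amine) in the established two-component borate-promoted Diels–Alder reaction of 2'-hydroxychalcones. Hydrolysis of 10 gives 11.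

2. Step 1.
   - Risk: ring opening of the sulfolenyl anion, double alkylation or alkylation at C5 may erode the supply of the diene precursor.
   - Fallback (sets out from 2, comes back at 4, bypassing steps 1 and 2): commercial but-1-en-3-yne undergoes Negishi carboalumination (AlMe3, Cp2ZrCl2 cat., ClCH2CH2Cl, rt). The syn addition gives dimethyl[(1E)-2-methylbuta-1,3-dien-1-yl]alane F3. F3 is coupled in the same flask with 2 under Pd(PPh3)4 catalysis (THF, rt), at the unsubstituted allyl terminus and with retention of the alkenyl geometry, to give 4.

3. Step 2.
   - Risk: loss of the volatile triene, thermal or SO2-induced polymerisation, and alkene isomerisation during the extrusion.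
   - Fallback (sets out from 6 and 7, comes back at 11): no diene is synthesised. Redistilled technical ocimene (a commercial E/Z mixture) is used in larger excess in step 4. This relies on kinetic selection, because the Z isomer cannot reach the s-cis conformation without a severe clash and should stay behind to be removed by evaporation. This fallback makes no new compound (F0).

**Further compounds**
F1 | step 4 | cardamonin, (E)-1-(2,4-dihydroxy-6-methoxyphenyl)-3-phenylprop-2-en-1-one | COc1cc(O)cc(O)c1C(=O)/C=C/c1ccccc1
F2 | step 4 | 4'-O-triisopropylsilylcardamonin | COc1cc(O[Si](C(C)C)(C(C)C)C(C)C)cc(O)c1C(=O)/C=C/c1ccccc1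
F3 | step 1 | dimethyl[(1E)-2-methylbuta-1,3-dien-1-yl]alane | C[Al](C)/C=C(\C)C=C
F0 | step 2 | none | none
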